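Ring A is disconnected at C4a–C5 and traced back to a 2-aryl-4-pyranone (ring C carrying ring B) whose C8a bears the other five ring A carbons as a branched β-methoxyacrylate. The key step exploits the 1,3,5-oxygen pattern of ring A (O on C5, C7 and C8a) together with the fact that C4a is the α-carbon of the ring C pyranone carbonyl. Base-induced attack of C4a on the side-chain ester should build and aromatise ring A in one operation, fixing 5-OH, 7-OMe and the 8-prenyl group without regiochemical ambiguity. The precursor is racemic methyl (E)-3-methoxy-7-methyl-4-(6-aryl-4-oxopyran-2-yl)octa-2,6-dienoate with O4' masked as an allyl ether.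

Key step: step 8

Remark on the chemistry: the cyclisation precursor is named as a 7-methylocta-2,6-dienoate, because a 3-methylbut-2-enyl (prenyl) group on the carbon that becomes C8 requires an eight-carbon main chain (a nona-2,7-dienoate would carry a homoprenyl group); tri-carbonyl and β-keto ester intermediates are drawn as keto tautomers although they should exist largely as enols.

Step 1
Reactants: 1 methyl 4-hydroxy-2-methoxybenzoate
Product: 2 methyl 4-(allyloxy)-2-methoxybenzoate
Conditions: allyl bromide, K2CO3, DMF, rt
Reagents that add atoms: allyl bromide, C=CCBr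
Why: Williamson ether synthesis: the phenoxide formed by K2CO3 should displace bromide from allyl bromide by SN2, and the methyl ester and aryl methyl ether are inert under these conditions.

Step 2
Reactants: 2 methyl 4-(allyloxy)-2-methoxybenzoate; 3 acetylacetone
Product: 4 1-[4-(allyloxy)-2-methoxyphenyl]hexane-1,3,5-trione
Conditions: 3 (2.5 equiv), LiN(iPr)2 (5 equiv), THF, −78 → 0 °C; then 2, 0 °C → rt; 1 M HCl
Reagents that add atoms: none
Why: Claisen-type acylation of a β-diketone 1,5-dianion: the terminal carbanion of dilithioacetylacetone is far more nucleophilic than the central enolate and should attack the aryl ester, the excess dianion absorbing the more acidic triketone so that the electron-rich ester is consumed.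

Step 3
Reactants: 4 1-[4-(allyloxy)-2-methoxyphenyl]hexane-1,3,5-trione
Product: 5 2-[4-(allyloxy)-2-methoxyphenyl]-6-methyl-4H-pyran-4-one
Conditions: CF3CO2H, CH2Cl2, rt
Reagents that add atoms: none
Why: Acid-catalysed cyclodehydration of a 1,3,5-triketone: the C1 enol oxygen adds to the protonated C5 carbonyl and loss of water gives the 4-pyranone, while the aryl allyl and methyl ethers should tolerate CF3CO2H at room temperature.

Step 4
Reactants: 5 2-[4-(allyloxy)-2-methoxyphenyl]-6-methyl-4H-pyran-4-one; 6 prenyl bromide
Product: 7 2-[4-(allyloxy)-2-methoxyphenyl]-6-(4-methylpent-3-en-1-yl)-4H-pyran-4-one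
Conditions: LiN(iPr)2 (1.05 equiv), THF, −78 °C; then 6, −78 → −20 °C
Reagents that add atoms: none
Why: Lateral (vinylogous) deprotonation of the 6-methyl group of the 4-pyranone gives an extended enolate that should be alkylated at the exocyclic carbon by SN2 attack on the primary allylic bromide, the only site of attack that restores the pyranone.

Step 5
Reactants: 7 2-[4-(allyloxy)-2-methoxyphenyl]-6-(4-methylpent-3-en-1-yl)-4H-pyran-4-one
Product: 8 2-{6-[4-(allyloxy)-2-methoxyphenyl]-4-oxo-4H-pyran-2-yl}-5-methylhex-4-enoic acid (racemic)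
Conditions: LiN(iPr)2 (1.2 equiv), THF, −78 °C; CO2 (excess), −78 → 0 °C; cold 1 M HCl to pH 3
Reagents that add atoms: carbon dioxide, O=C=O
Why: A second lateral lithiation can only occur at the CH2 attached to the pyranone (the aryl side has no α-hydrogen), and carboxylation of this anion with CO2 is a standard trapping that stops at the carboxylate; the new stereocentre forms racemic and is destroyed in step 8.

Step 6
Reactants: 8 2-{6-[4-(allyloxy)-2-methoxyphenyl]-4-oxo-4H-pyran-2-yl}-5-methylhex-4-enoic acid; 9 Meldrum's acid
Product: 11 methyl 4-{6-[4-(allyloxy)-2-methoxyphenyl]-4-oxo-4H-pyran-2-yl}-7-methyl-3-oxooct-6-enoate (racemic), via acyl Meldrum's acid adduct 10 (not isolated)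
Conditions: 9, DCC, DMAP, CH2Cl2, 0 °C → rt; filter; MeOH, reflux
Reagents that add atoms: methanol, CO
Why: Meldrum's acid homologation of a carboxylic acid to a β-keto ester: DCC/DMAP C-acylates 9, and methanolysis of adduct 10 in refluxing methanol releases acetone and CO2, a sequence that tolerates acids with an acidic α-hydrogen because it can also run through the ketene.

Step 7
Reactants: 11 methyl 4-{6-[4-(allyloxy)-2-methoxyphenyl]-4-oxo-4H-pyran-2-yl}-7-methyl-3-oxooct-6-enoate
Product: 12 methyl (2E)-4-{6-[4-(allyloxy)-2-methoxyphenyl]-4-oxo-4H-pyran-2-yl}-3-methoxy-7-methylocta-2,6-dienoate (racemic)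
Conditions: HC(OMe)3, TsOH·H2O (cat.), MeOH, rt → 45 °C
Reagents that add atoms: trimethyl orthoformate, COC(OC)OC
Why: Acid-catalysed ketal exchange with trimethyl orthoformate followed by loss of methanol toward the ester gives the conjugated β-methoxyacrylate under thermodynamic control, which should favour the E isomer (OMe anti to CO2Me) that holds the ester carbon cis to the prenyl-bearing carbon.

Step 8
Reactants: 12 methyl (2E)-4-{6-[4-(allyloxy)-2-methoxyphenyl]-4-oxo-4H-pyran-2-yl}-3-methoxy-7-methylocta-2,6-dienoate
Product: 14 2-[4-(allyloxy)-2-methoxyphenyl]-5-hydroxy-7-methoxy-8-(3-methylbut-2-en-1-yl)-4H-chromen-4-one, via 4a-H dienone 13 (not isolated)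
Conditions: LiN(SiMe3)2 (2.5 equiv), THF (0.02 M), −78 → 50 °C; 1 M HCl
Reagents that add atoms: none
Why: Proposed new method: LiN(SiMe3)2 should remove the C8–H, which is γ to both the pyranone carbonyl and the acrylate carbonyl, giving a delocalised lithium dienolate whose α-carbon C4a adds to the ester carbon C5 (lithium bridging O4 and the ester oxygen); loss of methoxide gives the 4a-H dienone 13, and removal of its doubly activated C4a–H by the second equivalent of base aromatises ring A irreversibly to the 5-phenoxide. The closest known reactions are base-mediated Claisen cyclisations of pyranone-masked poly-β-keto esters to acylphloroglucinols and Dieckmann condensations of dienolates. Ring A closes in a 6-(enolexo)-exo-trig mode, which is stereoelectronically favoured. No stereocentre is formed, and the racemic centre at C8 becomes an aromatic carbon. The step needs C4a, not C8 or an intermolecular partner, to attack C5: the E enol ether holds C5 cis to C8 so that only C4a can reach it through a six-membered transition state, and high dilution suppresses intermolecular condensation. A non-nucleophilic amide base leaves the pyranone ring closed, so O1 stays on C8a and the prenyl group can only appear at C8.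

Step 9
Reactants: 14 2-[4-(allyloxy)-2-methoxyphenyl]-5-hydroxy-7-methoxy-8-(3-methylbut-2-en-1-yl)-4H-chromen-4-one
Product: 15 target
Conditions: Pd(PPh3)4 (5 mol %), morpholine, THF, rt
Reagents that add atoms: none
Why: Tsuji–Trost-type deallylation: Pd(PPh3)4 (zerovalent palladium) ionises the aryl allyl ether to a π-allyl complex that morpholine captures, conditions that should leave the C-prenyl group, the methyl ethers and the chelated 5-OH untouched.

Compound list
1 | methyl 4-hydroxy-2-methoxybenzoate | COC(=O)c1ccc(O)cc1OC | starting material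
2 | methyl 4-(allyloxy)-2-methoxybenzoate | COC(=O)c1ccc(OCC=C)cc1OC | intermediate
3 | acetylacetone (pentane-2,4-dione) | CC(=O)CC(C)=O | starting material
4 | 1-[4-(allyloxy)-2-methoxyphenyl]hexane-1,3,5-trione | CC(=O)CC(=O)CC(=O)c1ccc(OCC=C)cc1OC | intermediate
5 | 2-[4-(allyloxy)-2-methoxyphenyl]-6-methyl-4H-pyran-4-one | Cc1cc(=O)cc(-c2ccc(OCC=C)cc2OC)o1 | intermediate
6 | prenyl bromide (1-bromo-3-methylbut-2-ene) | CC(C)=CCBr | starting material
7 | 2-[4-(allyloxy)-2-methoxyphenyl]-6-(4-methylpent-3-en-1-yl)-4H-pyran-4-one | CC(C)=CCCc1cc(=O)cc(-c2ccc(OCC=C)cc2OC)o1 | intermediate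
8 | 2-{6-[4-(allyloxy)-2-methoxyphenyl]-4-oxo-4H-pyran-2-yl}-5-methylhex-4-enoic acid (racemic) | CC(C)=CCC(C(=O)O)c1cc(=O)cc(-c2ccc(OCC=C)cc2OC)o1 | intermediate
9 | Meldrum's acid (2,2-dimethyl-1,3-dioxane-4,6-dione) | CC1(C)OC(=O)CC(=O)O1 | starting material
10 | 5-(2-{6-[4-(allyloxy)-2-methoxyphenyl]-4-oxo-4H-pyran-2-yl}-5-methylhex-4-enoyl)-2,2-dimethyl-1,3-dioxane-4,6-dione (racemic) | CC(C)=CCC(C(=O)C1C(=O)OC(C)(C)OC1=O)c1cc(=O)cc(-c2ccc(OCC=C)cc2OC)o1 | intermediate (not isolated)
11 | methyl 4-{6-[4-(allyloxy)-2-methoxyphenyl]-4-oxo-4H-pyran-2-yl}-7-methyl-3-oxooct-6-enoate (racemic) | COC(=O)CC(=O)C(CC=C(C)C)c1cc(=O)cc(-c2ccc(OCC=C)cc2OC)o1 | intermediate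
12 | methyl (2E)-4-{6-[4-(allyloxy)-2-methoxyphenyl]-4-oxo-4H-pyran-2-yl}-3-methoxy-7-methylocta-2,6-dienoate (racemic) | COC(=O)/C=C(OC)\C(CC=C(C)C)c1cc(=O)cc(-c2ccc(OCC=C)cc2OC)o1 | intermediate
13 | 2-[4-(allyloxy)-2-methoxyphenyl]-7-methoxy-8-(3-methylbut-2-en-1-yl)-4aH-chromene-4,5-dione (racemic keto tautomer of 14) | COC1=CC(=O)C2C(=O)C=C(c3ccc(OCC=C)cc3OC)OC2=C1CC=C(C)C | intermediate (not isolated)
14 | 2-[4-(allyloxy)-2-methoxyphenyl]-5-hydroxy-7-methoxy-8-(3-methylbut-2-en-1-yl)-4H-chromen-4-one | C=CCOc1ccc(-c2cc(=O)c3c(O)cc(OC)c(CC=C(C)C)c3o2)c(OC)c1 | intermediate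
15 | 5-hydroxy-2-(4-hydroxy-2-methoxyphenyl)-7-methoxy-8-(3-methylbut-2-en-1-yl)-4H-chromen-4-one | COc1cc(O)ccc1-c1cc(=O)c2c(O)cc(OC)c(CC=C(C)C)c2o1 | target

Total step count: 9
Longest linear sequence: 9 steps (1 → 15)

Steps most likely to fail

Step 8 (proposed new method). The delocalised anion may not close, because the ester it has to attack is a deactivated vinylogous carbonate that shares the anion's conjugation. Alternatively, the pyranone may be opened by the methoxide that is released, which would lead to other condensations. The fallback uses known chemistry, sets out from 2 and returns at 14.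
- Saponification of 2 (LiOH, THF/H2O) should give 4-(allyloxy)-2-methoxybenzoic acid F1.
- Oxalyl chloride with catalytic DMF should convert it into 4-(allyloxy)-2-methoxybenzoyl chloride F2.
- The lithium polyanion of commercial 2',6'-dihydroxy-4'-methoxyacetophenone (SMILES CC(=O)c1c(O)cc(OC)cc1O; LiN(SiMe3)2, 4 equiv, THF, −78 °C) would be C-acylated by F2 to 1-[4-(allyloxy)-2-methoxyphenyl]-3-(2,6-dihydroxy-4-methoxyphenyl)propane-1,3-dione F3.
- H2SO4 (cat.) in AcOH at 95 °C should cyclodehydrate it to 2-[4-(allyloxy)-2-methoxyphenyl]-5-hydroxy-7-methoxy-4H-chromen-4-one F4; the two phenols are equivalent, so only one flavone can form.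
- O-Prenylation of the 5-OH with 6 (K2CO3, DMF, 60 °C) would give 2-[4-(allyloxy)-2-methoxyphenyl]-7-methoxy-5-[(3-methylbut-2-en-1-yl)oxy]-4H-chromen-4-one F5.
- A para-Claisen–Cope rearrangement catalysed by Eu(fod)3, that is Eu(C10H10F7O2)3 (trivalent europium, chelated between O4 and O5; NaHCO3, chlorobenzene, 85 °C), should carry the prenyl group via C6 to C8 and give 14. The 4'-O-allyl ether has no chelating carbonyl and should not rearrange at this temperature.

Step 5. The pyranonylacetic acid may lose CO2 during acidification or storage through its O-protonated form, and deprotonation of the secondary lateral position may be incomplete. The fallback sets out from 7 and returns at 11, bypassing 8 and 10: direct C-malonylation of the lateral anion. Lithiated 7 (2 equiv, from LiN(iPr)2, THF, −78 °C) would be added to methyl malonyl chloride (SMILES COC(=O)CC(=O)Cl, 1 equiv). Direct substitution at the acid chloride and addition to the derived carbomethoxyketene both lead to 11. One equivalent of the anion is spent as base, so half of 7 is expected back for recycling.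

Step 7. The acid may protonate the trisubstituted prenyl double bond, leading to addition of methanol or ring closure by the enol oxygen, and ketal formation at the branched ketone may be slow. The fallback sets out from 11 and returns at 12: kinetic O-alkylation of the free enolate with a hard electrophile (Cs2CO3, dimethyl sulfate, DMF, 0 °C) in place of acid-catalysed ketal exchange. A Z-rich mixture would be equilibrated to the E ester with catalytic iodine before step 8. A regio-isomer with the enol ether double bond toward C8 need not be removed, since deprotonation in step 8 gives the same delocalised anion.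

Further compounds
F1 | step 8 | 4-(allyloxy)-2-methoxybenzoic acid | C=CCOc1ccc(C(=O)O)c(OC)c1
F2 | step 8 | 4-(allyloxy)-2-methoxybenzoyl chloride | C=CCOc1ccc(C(Cl)=O)c(OC)c1
F3 | step 8 | 1-[4-(allyloxy)-2-methoxyphenyl]-3-(2,6-dihydroxy-4-methoxyphenyl)propane-1,3-dione | C=CCOc1ccc(C(=O)CC(=O)c2c(O)cc(OC)cc2O)c(OC)c1
F4 | step 8 | 2-[4-(allyloxy)-2-methoxyphenyl]-5-hydroxy-7-methoxy-4H-chromen-4-one | C=CCOc1ccc(-c2cc(=O)c3c(O)cc(OC)cc3o2)c(OC)c1
F5 | step 8 | 2-[4-(allyloxy)-2-methoxyphenyl]-7-methoxy-5-[(3-methylbut-2-en-1-yl)oxy]-4H-chromen-4-one | C=CCOc1ccc(-c2cc(=O)c3c(OCC=C(C)C)cc(OC)cc3o2)c(OC)c1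
F0 | step 5 | none | none
F0 | step 7 | none | none
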